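**Plan**
Retrosynthesis cuts, in this order: the O8 ester (acid 33), C11=C13, the lactone bond O6–C12 (back to a 1,4-diol), the ring bond C5–C6, the chain bond C7–C8, and in ring B C3=C4 and O–C5.
Forward: ring B (tetrahydrooxepine) is built first on a geraniol-derived tertiary alcohol. The C6–C7(C11–C12) unit is then joined to C8, and the C5–C6 bond closes ring A (oxepane) and the ten-membered carbocycle in one event. Ring C (lactone), the methylene group and the ester follow.
Enabling feature: C5 is both the carbon next to the bridging oxygen and the allylic end of the C3=C4–C15O2Me enoate. Moving the double bond to C4=C5 and placing acetate on C3 turns ring B into a cyclic β-alkoxyacrylate. Its β-carbon C5 accepts a C6 ketyl and gives the enoate back by loss of acetate, while C10, one oxygen away from C5, holds the tether.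
Stereochemistry: C10 comes from a catalytic Sharpless epoxidation and C7/C8 from a catalytic (E)-allylboration. C5 and C6 are relayed from C10 and C7 in the key step, and the two epoxide centres of the acid come from a second Sharpless epoxidation.

Key step: step 14

Numbering used in the names: C1H2–C2H2–C3H=C4(C15O2Me)–C5H(O)–C6H(O)–C7H–C8H(O)–C9H2–C10(C14H3)(O). The ether oxygen joins C5 and C10, and C11(=C13H2)–C12(=O)–O6 is the lactone. Ring A = O/C5–C10, ring B = O/C10/C1–C5, ring C = lactone.
Assumption 1: the acyl group is read literally as (2S,3R)-2,3-dimethyloxirane-2-carboxylate (methyl groups cis), that is, the epoxide of the tiglic rather than the angelic skeleton.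
Assumption 2: (R)-TRIP is taken to direct allylboronates to the Re face of RCHO, so (S)-TRIP is used. Its antipode is taken if the sense proves opposite.

**Step 1**
Reactants: 1 geraniol
Product: 2 (2S,3S)-2,3-epoxygeraniol
Conditions: Ti(OiPr)4 (cat.), L-(+)-diethyl tartrate (cat.), t-BuOOH, 4 Å MS, CH2Cl2, −20 °C
Reagents that add atoms: tert-butyl hydroperoxide, CC(C)(C)OO
Why: Sharpless asymmetric epoxidation of an (E)-allylic alcohol; the L-(+)-tartrate complex should deliver oxygen to the face that gives the (2S,3S)-epoxide and so fixes the future C10–O bond, while the remote trisubstituted alkene is not touched.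

**Step 2**
Reactants: 2 (2S,3S)-2,3-epoxygeraniol
Product: 3 (S)-3,7-dimethyloct-6-ene-1,3-diol
Conditions: LiAlH4, THF, 0 °C
Reagents that add atoms: none
Why: SN2 hydride opening of a 2,3-epoxy alcohol at the only accessible carbon (C2) leaves the tertiary C–O bond, and hence the configuration of C10, untouched.

**Step 3**
Reactants: 3 (S)-3,7-dimethyloct-6-ene-1,3-diol
Product: 4 (S)-1-(4-methoxybenzyloxy)-3,7-dimethyloct-6-en-3-ol
Conditions: NaH (1 equiv), 4-methoxybenzyl chloride, Bu4NI (cat.), THF–DMF, 0 °C
Reagents that add atoms: 4-methoxybenzyl chloride, COc1ccc(CCl)cc1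
Why: Williamson etherification; the primary alkoxide forms and reacts far faster than the tertiary one, and a benzyl-type group cannot migrate to the tertiary alkoxide in step 4 as a silyl group could.

**Step 4**
Reactants: 4 (S)-1-(4-methoxybenzyloxy)-3,7-dimethyloct-6-en-3-ol; 5 methyl 2-(bromomethyl)acrylate
Product: 6 methyl 2-({[(S)-1-(4-methoxybenzyloxy)-3,7-dimethyloct-6-en-3-yl]oxy}methyl)acrylate
Conditions: NaH, Bu4NI (cat.), THF–DMF, 0 °C to rt
Reagents that add atoms: none
Why: Williamson-type etherification of the tertiary alkoxide with a very reactive 2-(halomethyl)acrylate, for which SN2 and SN2′ attack give the same ether; C10 is not involved.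

**Step 5**
Reactants: 6 acrylate ether diene
Product: 7 methyl (S)-7-[2-(4-methoxybenzyloxy)ethyl]-7-methyl-2,5,6,7-tetrahydrooxepine-3-carboxylate (ring B)
Conditions: second-generation Hoveyda–Grubbs catalyst (cat.), toluene (0.005 M), 80 °C, argon sparge
Reagents that add atoms: none
Why: ring-closing metathesis of the 2-substituted acrylate with the prenyl terminus should close the seven-membered ring B as the trisubstituted C3=C4 enoate, driven by loss of a volatile alkene.

**Step 6**
Reactants: 7 ring B PMB ether
Product: 8 methyl (S)-7-(2-hydroxyethyl)-7-methyl-2,5,6,7-tetrahydrooxepine-3-carboxylate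
Conditions: DDQ, CH2Cl2–pH 7 buffer, 0 °C
Reagents that add atoms: none
Why: oxidative PMB cleavage by hydride abstraction at the electron-rich benzylic position; the electron-poor enoate and its allylic ether are inert.

**Step 7**
Reactants: 8 ring B primary alcohol
Product: 9 methyl (S)-7-methyl-7-(2-oxoethyl)-2,5,6,7-tetrahydrooxepine-3-carboxylate (C8 aldehyde)
Conditions: TEMPO (cat.), PhI(OAc)2, CH2Cl2, rt
Reagents that add atoms: none
Why: oxoammonium (TEMPO) oxidation stops at the aldehyde under neutral conditions, which avoids β-elimination of the tertiary ether.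

**Step 8**
Reactants: 10 4-(tert-butyldimethylsilyloxy)but-1-yne
Product: 11 (E)-2-[4-(tert-butyldimethylsilyloxy)but-1-enyl]-4,4,5,5-tetramethyl-1,3,2-dioxaborolane
Conditions: pinacolborane, Cp2Zr(H)Cl (cat.), Et3N (cat.), neat, 60 °C
Reagents that add atoms: pinacolborane, CC1(C)OBOC1(C)C
Why: zirconium-catalysed syn hydroboration of a terminal alkyne gives the (E)-alkenylboronate regio- and stereoselectively.

**Step 9**
Reactants: 11 (E)-alkenylboronate
Product: 13 (E)-2-[5-(tert-butyldimethylsilyloxy)pent-2-enyl]-4,4,5,5-tetramethyl-1,3,2-dioxaborolane, via boronate complex 12 (not isolated)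
Conditions: BrCH2Cl, n-BuLi, THF, −78 °C to rt
Reagents that add atoms: bromochloromethane, ClCBr
Why: Matteson homologation; chloromethyllithium adds to boron, and 1,2-migration of the alkenyl group with loss of chloride inserts CH2 with retention of the (E)-geometry.

**Step 10**
Reactants: 9 C8 aldehyde; 13 (E)-allylboronate
Product: 15 anti-homoallylic alcohol (7S,8R,10S) carrying C8-OH, C7 vinyl (C6) and C7 CH2CH2OTBS (C11–C12) on ring B, via borate ester 14 (not isolated)
Conditions: (S)-TRIP (3,3′-bis(2,4,6-triisopropylphenyl)-BINOL hydrogen phosphate, cat.), 4 Å MS, toluene, −30 to 0 °C; aq NaHCO3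
Reagents that add atoms: none
Why: chiral phosphoric acid-catalysed allylboration through a closed chair (Zimmerman–Traxler) transition state; the (E)-boronate sets the C7/C8 anti relation, and the catalyst directs attack to the Si face of the aldehyde, overriding the remote C10 centre.

**Step 11**
Reactants: 15 anti-homoallylic alcohol
Product: 16 bis-TBS ether (7S,8R,10S)
Conditions: TBSOTf, 2,6-lutidine, CH2Cl2, −78 to 0 °C
Reagents that add atoms: tert-butyldimethylsilyl triflate, CC(C)(C)[Si](C)(C)OS(=O)(=O)C(F)(F)F
Why: silylation of a hindered secondary alcohol with a silyl triflate and a non-nucleophilic base; no stereocentre is touched.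

**Step 12**
Reactants: 16 bis-TBS ether
Product: 18 C6 aldehyde (7R,8R,10S), via ozonide 17 (not isolated)
Conditions: O3, CH2Cl2, −78 °C (Sudan red endpoint); PPh3, −78 °C to rt
Reagents that add atoms: ozone, [O-][O+]=O
Why: ozonolysis; electrophilic ozone selects the unactivated vinyl group over the ester-deactivated C3=C4 bond, and the neutral reductive work-up keeps the α-stereocentre C7.

**Step 13**
Reactants: 18 C6 aldehyde
Product: 21 cyclic β-alkoxyacrylate with C3 acetate (7R,8R,10S; C3 epimers), via hydroperoxide 19 (not isolated), via allylic alcohol 20 (not isolated)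
Conditions: O2, tetraphenylporphyrin (cat.), BHT (trace), visible light, CCl4, 0 °C; PPh3 (1.0 equiv); then Ac2O, pyridine, DMAP (cat.), 0 °C
Reagents that add atoms: dioxygen, O=O; acetic anhydride, CC(=O)OC(C)=O
Why: Schenck ene reaction of singlet oxygen with an α,β-unsaturated ester, which takes hydrogen from the alkyl group geminal to the ester (C5H2) and puts oxygen on the β-carbon C3, so that the double bond moves to C4=C5; phosphine reduction and acetylation follow in the same flask, and the C3 configuration is irrelevant because C3 becomes sp2 in step 14.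

**Step 14**
Reactants: 21 cyclic β-alkoxyacrylate with C3 acetate
Product: 22 methyl (5R,6S,7S,8R,10S)-5,10-epoxy-6-hydroxy-8-(TBSO)-7-[2-(TBSO)ethyl]-10-methylcyclodec-3-ene-4-carboxylate (11-oxabicyclo[4.4.1]undecene core)
Conditions: SmI2 (0.1 M in THF, 3 equiv), slow addition of 21 (final 0.005 M), THF, −78 to 0 °C; aq Rochelle salt–NaHCO3
Reagents that add atoms: none
Why: Proposed new method: electron transfer from SmI2 to the C6 aldehyde gives a ketyl radical that adds to C5, the β-carbon of the ring-embedded β-alkoxyacrylate, a second electron turns the C4 radical into a trivalent samarium enolate, and this enolate expels the C3 acetate (E1cB), so that the C3=C4 enoate of the target is restored in the same event; the closest known reactions are the SmI2 reductive cyclisation of aldehyde-tethered β-alkoxyacrylates used for 2,3-trans oxepanes and the SmI2 ketyl–olefin coupling/β-elimination sequence, which have not been merged on an endocyclic acceptor to close a bridged ring. The new bond closes ring A in a 7-exo-trig mode and, seen along the carbon perimeter, the ten-membered carbocycle in a 10-endo-trig mode. C5 is controlled by C10, because the tether C9–C8–C7–C6 hangs from C10 next to the ring oxygen and can reach only the face of C4=C5 syn to it. C6 is controlled by the usual transition state of this cyclisation, with the ketyl oxygen anti to the ring oxygen and bridged through samarium to the ester carbonyl on C4, and with the C11 branch of C7 pseudo-equatorial, which should give H5/H6 trans and H6/H7 trans. Chemoselectivity rests on the aldehyde being the only group that SmI2 in plain THF reduces (vinylogous carbonate, acetate and silyl ethers are inert), regioselectivity on C5 being the only acceptor carbon within reach, and high dilution suppresses pinacol coupling. Both C3 epimers of 21 converge because C3 becomes sp2.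

**Step 15**
Reactants: 22 bicyclic hydroxy enoate
Product: 23 1,4-diol (5R,6S,7S,8R,10S) with C6-OH and C12-OH free and O8 still TBS-protected
Conditions: camphorsulfonic acid (cat.), MeOH–CH2Cl2, 0 °C
Reagents that add atoms: none
Why: acid-catalysed methanolysis distinguishes the unhindered primary silyl ether from the hindered secondary one at C8.

**Step 16**
Reactants: 23 1,4-diol
Product: 25 tricyclic trans-fused γ-lactone (5R,6S,7S,8R,10S) with C11H2 and O8-TBS, via lactol 24 (not isolated)
Conditions: TEMPO (cat.), PhI(OAc)2 (2.5 equiv), CH2Cl2, rt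
Reagents that add atoms: none
Why: TEMPO/PhI(OAc)2 oxidative lactonisation of a 1,4-diol; the primary alcohol is oxidised first, O6 traps the aldehyde as the lactol, and this is oxidised on, the trans fusion being already fixed by C6 and C7.

**Step 17**
Reactants: 25 tricyclic γ-lactone
Product: 28 α-methylene lactone with O8-TBS (5R,6S,7S,8R,10S), via Mannich base 26 (not isolated), via ammonium iodide 27 (not isolated)
Conditions: LDA, THF, −78 °C; CH2=NMe2+ I−, −78 °C to rt; MeI, THF–MeOH, rt; aq NaHCO3, CH2Cl2
Reagents that add atoms: dimethyl(methylidene)ammonium iodide, C=[N+](C)C.[I-]; iodomethane, CI (into 27 only)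
Why: kinetic lactone enolate formation, Mannich reaction with Eschenmoser's salt, N-methylation and Hofmann-type elimination form the standard α-methylenation of γ-lactones; the lactone α-CH2 is the most acidic site (the enoate offers only γ-hydrogens) and C11 ends sp2.

**Step 18**
Reactants: 28 α-methylene lactone with O8-TBS
Product: 29 C8 alcohol (5R,6S,7R,8R,10S)
Conditions: HF·pyridine, THF, 0 °C to rt
Reagents that add atoms: none
Why: fluoride-mediated desilylation under mildly acidic conditions, which the α-methylene lactone and the enoate tolerate.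

**Step 19**
Reactants: 30 (E)-2-methylbut-2-en-1-ol (tiglyl alcohol)
Product: 31 [(2R,3R)-2,3-dimethyloxiran-2-yl]methanol
Conditions: Ti(OiPr)4 (cat.), D-(−)-diethyl tartrate (cat.), t-BuOOH, 4 Å MS, CH2Cl2, −20 °C
Reagents that add atoms: tert-butyl hydroperoxide, CC(C)(C)OO
Why: Sharpless asymmetric epoxidation; the D-(−)-tartrate should give the (2R,3R)-epoxy alcohol, and the (E)-alkene geometry fixes the cis relation of the two methyl groups.

**Step 20**
Reactants: 31 epoxy alcohol
Product: 33 (2S,3R)-2,3-dimethyloxirane-2-carboxylic acid, via epoxy aldehyde 32 (not isolated)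
Conditions: TEMPO (cat.), PhI(OAc)2 (2.2 equiv), MeCN–H2O, rt
Reagents that add atoms: water, O
Why: TEMPO/PhI(OAc)2 oxidation in aqueous acetonitrile takes the primary alcohol through the aldehyde hydrate to the acid without opening the epoxide; the C2 descriptor changes from R to S only through the priority change.

**Step 21**
Reactants: 29 C8 alcohol; 33 epoxy acid
Product: 35 target CNP0240298.1, via mixed anhydride 34 (not isolated)
Conditions: 33, 2,4,6-trichlorobenzoyl chloride, Et3N, toluene, rt; then 29, DMAP, rt
Reagents that add atoms: 2,4,6-trichlorobenzoyl chloride, O=C(Cl)c1c(Cl)cc(Cl)cc1Cl (into 34 only)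
Why: Yamaguchi esterification; the mixed anhydride activates the hindered α-quaternary acid for DMAP-mediated acyl transfer to the hindered C8 alcohol, with retention at every stereocentre.

**Compound list**
1 | geraniol | CC(C)=CCC/C(C)=C/CO | starting material
2 | (2S,3S)-2,3-epoxygeraniol | OC[C@@H]1O[C@@]1(C)CCC=C(C)C | intermediate
3 | (S)-3,7-dimethyloct-6-ene-1,3-diol | OCC[C@](O)(C)CCC=C(C)C | intermediate
4 | (S)-1-(4-methoxybenzyloxy)-3,7-dimethyloct-6-en-3-ol | COc1ccc(COCC[C@](O)(C)CCC=C(C)C)cc1 | intermediate
5 | methyl 2-(bromomethyl)acrylate | C=C(CBr)C(=O)OC | starting material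
6 | acrylate ether diene | COc1ccc(COCC[C@](OCC(=C)C(=O)OC)(C)CCC=C(C)C)cc1 | intermediate
7 | ring B enoate, PMB ether | COc1ccc(COCC[C@]2(C)CCC=C(C(=O)OC)CO2)cc1 | intermediate
8 | ring B enoate, primary alcohol | OCC[C@]1(C)CCC=C(C(=O)OC)CO1 | intermediate
9 | ring B enoate, C8 aldehyde | O=CC[C@]1(C)CCC=C(C(=O)OC)CO1 | intermediate
10 | 4-(tert-butyldimethylsilyloxy)but-1-yne | C#CCCO[Si](C)(C)C(C)(C)C | starting material
11 | (E)-alkenyl pinacolboronate | CC1(C)OB(/C=C/CCO[Si](C)(C)C(C)(C)C)OC1(C)C | intermediate
12 | lithium (chloromethyl)boronate complex | [Li+].ClC[B-]1(/C=C/CCO[Si](C)(C)C(C)(C)C)OC(C)(C)C(C)(C)O1 | intermediate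
13 | (E)-allyl pinacolboronate | CC1(C)OB(C/C=C/CCO[Si](C)(C)C(C)(C)C)OC1(C)C | intermediate
14 | O8 pinacolborate of 15 | C=C[C@H](CCO[Si](C)(C)C(C)(C)C)[C@H](OB1OC(C)(C)C(C)(C)O1)C[C@]1(C)CCC=C(C(=O)OC)CO1 | intermediate
15 | anti-homoallylic alcohol (7S,8R,10S) | C=C[C@H](CCO[Si](C)(C)C(C)(C)C)[C@H](O)C[C@]1(C)CCC=C(C(=O)OC)CO1 | intermediate
16 | bis-TBS ether (7S,8R,10S) | C=C[C@H](CCO[Si](C)(C)C(C)(C)C)[C@H](O[Si](C)(C)C(C)(C)C)C[C@]1(C)CCC=C(C(=O)OC)CO1 | intermediate
17 | ozonide of 16 | C1OC(OO1)[C@H](CCO[Si](C)(C)C(C)(C)C)[C@H](O[Si](C)(C)C(C)(C)C)C[C@]1(C)CCC=C(C(=O)OC)CO1 | intermediate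
18 | C6 aldehyde (7R,8R,10S) | O=C[C@H](CCO[Si](C)(C)C(C)(C)C)[C@H](O[Si](C)(C)C(C)(C)C)C[C@]1(C)CCC=C(C(=O)OC)CO1 | intermediate
19 | C3 hydroperoxide, C4=C5 (C3 epimers) | O=C[C@H](CCO[Si](C)(C)C(C)(C)C)[C@H](O[Si](C)(C)C(C)(C)C)C[C@]1(C)CCC(OO)C(C(=O)OC)=CO1 | intermediate
20 | C3 allylic alcohol, C4=C5 (C3 epimers) | O=C[C@H](CCO[Si](C)(C)C(C)(C)C)[C@H](O[Si](C)(C)C(C)(C)C)C[C@]1(C)CCC(O)C(C(=O)OC)=CO1 | intermediate
21 | C3 acetate, cyclic β-alkoxyacrylate (C3 epimers) | O=C[C@H](CCO[Si](C)(C)C(C)(C)C)[C@H](O[Si](C)(C)C(C)(C)C)C[C@]1(C)CCC(OC(C)=O)C(C(=O)OC)=CO1 | intermediate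
22 | bicyclic hydroxy enoate (5R,6S,7S,8R,10S) | O[C@H]2[C@H](CCO[Si](C)(C)C(C)(C)C)[C@H](O[Si](C)(C)C(C)(C)C)C[C@]1(C)CCC=C(C(=O)OC)[C@H]2O1 | intermediate
23 | 1,4-diol, O8-TBS | O[C@H]2[C@H](CCO)[C@H](O[Si](C)(C)C(C)(C)C)C[C@]1(C)CCC=C(C(=O)OC)[C@H]2O1 | intermediate
24 | lactol, O8-TBS | C1C(O)O[C@H]2[C@H]1[C@H](O[Si](C)(C)C(C)(C)C)C[C@]1(C)CCC=C(C(=O)OC)[C@H]2O1 | intermediate
25 | tricyclic γ-lactone, O8-TBS | C1C(=O)O[C@H]2[C@H]1[C@H](O[Si](C)(C)C(C)(C)C)C[C@]1(C)CCC=C(C(=O)OC)[C@H]2O1 | intermediate
26 | C11 dimethylaminomethyl lactone (C11 epimers) | CN(C)CC1C(=O)O[C@H]2[C@H]1[C@H](O[Si](C)(C)C(C)(C)C)C[C@]1(C)CCC=C(C(=O)OC)[C@H]2O1 | intermediate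
27 | trimethylammonium iodide of 26 | [I-].C[N+](C)(C)CC1C(=O)O[C@H]2[C@H]1[C@H](O[Si](C)(C)C(C)(C)C)C[C@]1(C)CCC=C(C(=O)OC)[C@H]2O1 | intermediate
28 | α-methylene lactone, O8-TBS | C=C1C(=O)O[C@H]2[C@H]1[C@H](O[Si](C)(C)C(C)(C)C)C[C@]1(C)CCC=C(C(=O)OC)[C@H]2O1 | intermediate
29 | α-methylene lactone, C8 alcohol | C=C1C(=O)O[C@H]2[C@H]1[C@H](O)C[C@]1(C)CCC=C(C(=O)OC)[C@H]2O1 | intermediate
30 | (E)-2-methylbut-2-en-1-ol | C/C=C(\C)CO | starting material
31 | [(2R,3R)-2,3-dimethyloxiran-2-yl]methanol | OC[C@@]1(C)O[C@@H]1C | intermediate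
32 | (2S,3R)-2,3-dimethyloxirane-2-carbaldehyde | O=C[C@@]1(C)O[C@@H]1C | intermediate
33 | (2S,3R)-2,3-dimethyloxirane-2-carboxylic acid | OC(=O)[C@@]1(C)O[C@@H]1C | intermediate
34 | mixed 2,4,6-trichlorobenzoic anhydride of 33 | O=C(OC(=O)[C@@]1(C)O[C@@H]1C)c1c(Cl)cc(Cl)cc1Cl | intermediate
35 | CNP0240298.1 | C=C1C(=O)O[C@H]2[C@H]1[C@H](OC(=O)[C@@]1(C)O[C@@H]1C)C[C@]1(C)CCC=C(C(=O)OC)[C@H]2O1 | target

**Count**
Total: 21 steps. Longest linear sequence: 17 steps from geraniol (steps 1–7, 10–18 and 21).

**Steps most likely to fail**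

Step 14. The 7-exo closure onto a trisubstituted, donor-substituted acceptor may be slower than hydrogen abstraction or pinacol coupling of the ketyl. The C8 silyl ether has to become pseudo-axial in the transition state, and facial selectivity at C6 may erode. The fallback is a two-electron route with known chemistry and sets out from 21. Stannylation of the allylic acetate with hexabutylditin, catalysed by the zerovalent palladium complex Pd(PPh3)4, should give the ring-embedded γ-alkoxyallylstannane F1 (tin on C3, C4=C5 kept). BF3·OEt2 in CH2Cl2 at −78 °C then brings about the intramolecular SE2′ addition of C5 to the C6 aldehyde. This Lewis-acid allylstannane–aldehyde cyclisation is established for 2,3-trans cyclic ethers and for 2-(alkoxycarbonyl)allylstannanes. The fallback comes back at 22.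

Step 13. The ene reaction of the electron-poor alkene is slow, so autoxidation of the free aldehyde during the long irradiation, or hydrogen abstraction at C2, may compete. The fallback sets out from 16. Dihydroxylation of the vinyl group (OsO4 cat., NMO) gives the terminal glycol F2, which carries C6 as a masked aldehyde. Photooxygenation gives the hydroperoxide F3 and PPh3 the triol F4. NaIO4 in aqueous THF then cleaves the glycol under neutral conditions. The fallback comes back at 20, which is acetylated to 21 as before.

Step 5. Neither alkene is a good site of initiation, since one is trisubstituted and the other a 1,1-disubstituted acrylate, so catalyst decay or dimerisation may outrun ring closure. The fallback uses olefination instead of metathesis and sets out from 4. Base-catalysed oxa-Michael addition of the tertiary alcohol to trimethyl 2-phosphonoacrylate gives the phosphonate F5. Ozonolysis of the prenyl alkene gives the aldehyde F6. An intramolecular Horner–Wadsworth–Emmons reaction (LiCl, DBU, MeCN, high dilution) then closes ring B. The fallback comes back at 7.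

**Further compounds**
F1 | step 14 | ring-embedded γ-alkoxyallylstannane (tin on C3) | O=C[C@H](CCO[Si](C)(C)C(C)(C)C)[C@H](O[Si](C)(C)C(C)(C)C)C[C@]1(C)CCC([Sn](CCCC)(CCCC)CCCC)C(C(=O)OC)=CO1
F2 | step 13 | terminal glycol from 16 | OCC(O)[C@H](CCO[Si](C)(C)C(C)(C)C)[C@H](O[Si](C)(C)C(C)(C)C)C[C@]1(C)CCC=C(C(=O)OC)CO1
F3 | step 13 | C3 hydroperoxide of the glycol | OCC(O)[C@H](CCO[Si](C)(C)C(C)(C)C)[C@H](O[Si](C)(C)C(C)(C)C)C[C@]1(C)CCC(OO)C(C(=O)OC)=CO1
F4 | step 13 | triol | OCC(O)[C@H](CCO[Si](C)(C)C(C)(C)C)[C@H](O[Si](C)(C)C(C)(C)C)C[C@]1(C)CCC(O)C(C(=O)OC)=CO1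
F5 | step 5 | oxa-Michael phosphonate | COc1ccc(COCC[C@](OCC(C(=O)OC)P(=O)(OC)OC)(C)CCC=C(C)C)cc1
F6 | step 5 | phosphonate aldehyde | COc1ccc(COCC[C@](OCC(C(=O)OC)P(=O)(OC)OC)(C)CCC=O)cc1
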